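The plan rests on cutting two bonds of ring B, C5–C10 and C6–C7. Ring B (C5 to C10, labdane numbering) contains the only ring alkene, C8=C9, opposite the two oxygen-bearing carbons C6 and C7, so it can be read as a [4+2] adduct of a C7=C8–C9=C10 diene and a C5=C6 dienophile held together by the C1–C4 chain. A single intramolecular Diels–Alder reaction of an acyclic nitro-triene should therefore build rings A and B and the stereocentres C5, C6, C7 and C10 together. The precursor has an (E)-nitroalkene, an (E)-silyl dienol ether, a geometry-defined tetrasubstituted C9=C10 alkene and the Z side chain.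

Key step: step 14

Remark: the sense of induction of the thiourea catalyst in step 14 cannot be predicted, so the form that leads to 23 is to be identified by a test reaction; atoms carry labdane numbers throughout.

Step 1
Reactants: 1 (2Z)-3-methylpent-2-en-4-yn-1-ol
Product: 2 tert-butyl(dimethyl){[(2Z)-3-methylpent-2-en-4-yn-1-yl]oxy}silane
Conditions: TBSCl, imidazole, CH2Cl2, 0 °C to rt
Reagents that add atoms: tert-butyldimethylsilyl chloride, CC(C)(C)[Si](C)(C)Cl
Why: Imidazole-mediated silylation of the primary allylic alcohol (silyl ether formation) is unproblematic, and the Z-enyne, which already holds the C13=C14 geometry of the target, is not touched.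

Step 2
Reactants: 2 tert-butyl(dimethyl){[(2Z)-3-methylpent-2-en-4-yn-1-yl]oxy}silane
Product: 3 tert-butyl(dimethyl){[(2Z)-3-methylpenta-2,4-dien-1-yl]oxy}silane
Conditions: H2 (1 atm), Pd/CaCO3–Pb(OAc)2, quinoline, hexane, rt, stopped after one equivalent of H2
Reagents that add atoms: none
Why: Lindlar semihydrogenation stops at the alkene for a terminal alkyne, so the enyne should give the conjugated diene with the trisubstituted Z alkene and the silyl ether unchanged.

Step 3
Reactants: 3 tert-butyl(dimethyl){[(2Z)-3-methylpenta-2,4-dien-1-yl]oxy}silane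
Product: 5 tert-butyl{[(2Z)-5-iodo-3-methylpent-2-en-1-yl]oxy}dimethylsilane, via alkylzirconocene chloride 4 (not isolated)
Conditions: Cp2Zr(H)Cl, THF, rt; then I2, 0 °C
Reagents that add atoms: iodine, II
Why: Hydrozirconation adds Zr–H across the less hindered terminal vinyl group of a 1,3-diene with zirconium on the end carbon, and iodinolysis of the C–Zr bond (hydrozirconation–iodination) should deliver the primary iodide at C11 while the Z alkene survives because iodine is consumed by the much faster metal–carbon cleavage.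

Step 4
Reactants: 5 tert-butyl{[(2Z)-5-iodo-3-methylpent-2-en-1-yl]oxy}dimethylsilane; 6 methyl acetoacetate
Product: 7 methyl (5Z)-2-acetyl-7-{[tert-butyl(dimethyl)silyl]oxy}-5-methylhept-5-enoate (racemic)
Conditions: NaH, THF/DMF, 0 to 50 °C
Reagents that add atoms: none
Why: Acetoacetic ester alkylation: the soft, weakly basic sodium enolate should displace the primary iodide by SN2 at C11 in preference to elimination, and the stereocentre formed at C9 is of no consequence because step 5 makes this carbon trigonal.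

Step 5
Reactants: 7 methyl (5Z)-2-acetyl-7-{[tert-butyl(dimethyl)silyl]oxy}-5-methylhept-5-enoate
Product: 8 methyl (2E)-2-[(3Z)-5-{[tert-butyl(dimethyl)silyl]oxy}-3-methylpent-3-en-1-yl]-3-{[(4-methylphenyl)sulfonyl]oxy}but-2-enoate
Conditions: TsCl, N-methylimidazole, Et3N, MeCN, 0 °C to rt
Reagents that add atoms: p-toluenesulfonyl chloride, Cc1ccc(cc1)S(=O)(=O)Cl
Why: Stereoselective enol sulfonylation of an α-substituted β-keto ester: the N-sulfonylimidazolium species formed from TsCl and N-methylimidazole tosylates the non-chelated ammonium enolate in its extended form, which places the tosyloxy group anti to the ester (2E) and thereby fixes the C9=C10 geometry of the whole route.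

Step 6
Reactants: 8 methyl (2E)-2-[(3Z)-5-{[tert-butyl(dimethyl)silyl]oxy}-3-methylpent-3-en-1-yl]-3-{[(4-methylphenyl)sulfonyl]oxy}but-2-enoate; 9 2,2-dimethylpent-4-enal
Product: 11 methyl (2E)-2-[(3Z)-5-{[tert-butyl(dimethyl)silyl]oxy}-3-methylpent-3-en-1-yl]-8-hydroxy-3,7,7-trimethyloct-2-enoate, via bis-boron adduct 10 (not isolated)
Conditions: 9, 9-BBN (2.2 equiv), THF, 0 °C to rt; then 8, Pd(OAc)2, SPhos, K3PO4, THF/H2O, 60 °C
Reagents that add atoms: none
Why: 9-BBN reduces the hindered aldehyde to its borinate and hydroborates the terminal alkene at C1 (anti-Markovnikov), and the B-alkyl-9-BBN then couples with the electron-poor enol tosylate in a B-alkyl Suzuki–Miyaura reaction with retention of alkene geometry, so that C1 ends up cis to C11 and trans to the ester carbon C8, while the aqueous base frees the C5 hydroxyl.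

Step 7
Reactants: 11 methyl (2E)-2-[(3Z)-5-{[tert-butyl(dimethyl)silyl]oxy}-3-methylpent-3-en-1-yl]-8-hydroxy-3,7,7-trimethyloct-2-enoate
Product: 13 (3E)-3-[(3Z)-5-{[tert-butyl(dimethyl)silyl]oxy}-3-methylpent-3-en-1-yl]-9-hydroxy-4,8,8-trimethylnon-3-en-2-one, via α-silyl ketone 12 (not isolated)
Conditions: Me3SiCH2Li (3.5 equiv), THF/pentane, −78 to 0 °C; then MeOH, rt; aqueous work-up
Reagents that add atoms: (trimethylsilyl)methyllithium, [Li]C[Si](C)(C)C
Why: Addition of (trimethylsilyl)methyllithium to the ester stops at the ketone stage because the α-silyl ketone is enolised at once by further reagent, and methanolysis of its C–Si bond then gives the methyl ketone (ester to methyl ketone conversion), one equivalent of reagent being spent on the free hydroxyl.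

Step 8
Reactants: 13 (3E)-3-[(3Z)-5-{[tert-butyl(dimethyl)silyl]oxy}-3-methylpent-3-en-1-yl]-9-hydroxy-4,8,8-trimethylnon-3-en-2-one
Product: 14 (6E)-7-[(3Z)-5-{[tert-butyl(dimethyl)silyl]oxy}-3-methylpent-3-en-1-yl]-2,2,6,8-tetramethylnona-6,8-dien-1-ol
Conditions: Ph3PCH3Br, KOtBu, THF, 0 °C to rt
Reagents that add atoms: methyltriphenylphosphonium bromide, [Br-].C[P+](c1ccccc1)(c1ccccc1)c1ccccc1
Why: Wittig methylenation of the conjugated methyl ketone, a transformation that works on β-ionone-type enones, should install C7 as a terminal methylene without disturbing the tetrasubstituted C9=C10 alkene.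

Step 9
Reactants: 14 (6E)-7-[(3Z)-5-{[tert-butyl(dimethyl)silyl]oxy}-3-methylpent-3-en-1-yl]-2,2,6,8-tetramethylnona-6,8-dien-1-ol
Product: 16 (3E)-3-[(3Z)-5-{[tert-butyl(dimethyl)silyl]oxy}-3-methylpent-3-en-1-yl]-2,4,8,8-tetramethylnon-3-ene-1,9-diol (racemic), via alkylborane 15 (not isolated)
Conditions: 9-BBN (2.5 equiv), THF, 0 °C to rt; then NaOH, H2O2, 0 °C
Reagents that add atoms: hydrogen peroxide, OO
Why: Hydroboration–oxidation with 9-BBN, which reacts far faster with a 1,1-disubstituted terminal alkene than with tri- or tetrasubstituted ones and places boron on the terminal carbon, should give the C7 primary alcohol; the C8 stereocentre arises racemic and is erased in step 11.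

Step 10
Reactants: 16 (3E)-3-[(3Z)-5-{[tert-butyl(dimethyl)silyl]oxy}-3-methylpent-3-en-1-yl]-2,4,8,8-tetramethylnon-3-ene-1,9-diol
Product: 17 (3E)-3-[(3Z)-5-{[tert-butyl(dimethyl)silyl]oxy}-3-methylpent-3-en-1-yl]-2,4,8,8-tetramethylnon-3-enedial (racemic)
Conditions: Dess–Martin periodinane, pyridine, CH2Cl2, 0 °C to rt
Reagents that add atoms: none
Why: Dess–Martin oxidation of both primary alcohols under pyridine buffering gives the dialdehyde without acid or strong base that could move the C9=C10 alkene into conjugation with the C7 aldehyde.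

Step 11
Reactants: 17 (3E)-3-[(3Z)-5-{[tert-butyl(dimethyl)silyl]oxy}-3-methylpent-3-en-1-yl]-2,4,8,8-tetramethylnon-3-enedial
Product: 18 (6E,8E)-9-{[tert-butyl(dimethyl)silyl]oxy}-7-[(3Z)-5-{[tert-butyl(dimethyl)silyl]oxy}-3-methylpent-3-en-1-yl]-2,2,6,8-tetramethylnona-6,8-dienal
Conditions: TBSOTf (1.2 equiv), Et3N, CH2Cl2, −78 °C
Reagents that add atoms: tert-butyldimethylsilyl trifluoromethanesulfonate, CC(C)(C)[Si](C)(C)OS(=O)(=O)C(F)(F)F
Why: Soft enolisation with a silyl triflate and a tertiary amine can only involve the C7 aldehyde, since the C5 aldehyde has no α-hydrogen, and allylic 1,3-strain should steer the silyloxy group cis to the C8 methyl and trans to C9 (the E enol ether), any Z isomer being unable to react in step 14 and removable there.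

Step 12
Reactants: 18 (6E,8E)-9-{[tert-butyl(dimethyl)silyl]oxy}-7-[(3Z)-5-{[tert-butyl(dimethyl)silyl]oxy}-3-methylpent-3-en-1-yl]-2,2,6,8-tetramethylnona-6,8-dienal; 19 nitromethane
Product: 20 (7E,9E)-10-{[tert-butyl(dimethyl)silyl]oxy}-8-[(3Z)-5-{[tert-butyl(dimethyl)silyl]oxy}-3-methylpent-3-en-1-yl]-3,3,7,9-tetramethyl-1-nitrodeca-7,9-dien-2-ol (racemic)
Conditions: 19 (excess), tetramethylguanidine (cat.), THF, 0 °C to rt
Reagents that add atoms: none
Why: Henry (nitroaldol) reaction: the guanidine base generates the nitronate of nitromethane, which adds to the non-enolisable neopentyl aldehyde under conditions mild enough for both silyl ethers; the carbinol stereocentre is lost in step 13.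

Step 13
Reactants: 20 (7E,9E)-10-{[tert-butyl(dimethyl)silyl]oxy}-8-[(3Z)-5-{[tert-butyl(dimethyl)silyl]oxy}-3-methylpent-3-en-1-yl]-3,3,7,9-tetramethyl-1-nitrodeca-7,9-dien-2-ol
Product: 22 (1E,7E,9E)-10-{[tert-butyl(dimethyl)silyl]oxy}-8-[(3Z)-5-{[tert-butyl(dimethyl)silyl]oxy}-3-methylpent-3-en-1-yl]-3,3,7,9-tetramethyl-1-nitrodeca-1,7,9-triene, via nitro mesylate 21 (not isolated)
Conditions: MsCl, Et3N, CH2Cl2, −40 to −10 °C; cold work-up, used at once
Reagents that add atoms: none
Why: Mesylation of the β-nitro alcohol and E1cB elimination by triethylamine (nitroaldol dehydration) should give the more stable (E)-nitroalkene, which cannot deconjugate because C4 is quaternary, and working cold keeps the triene from cyclising before the catalyst is added.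

Step 14
Reactants: 22 (1E,7E,9E)-10-{[tert-butyl(dimethyl)silyl]oxy}-8-[(3Z)-5-{[tert-butyl(dimethyl)silyl]oxy}-3-methylpent-3-en-1-yl]-3,3,7,9-tetramethyl-1-nitrodeca-1,7,9-triene
Product: 23 (5S,6R,7S,10S)-7α,15-bis{[tert-butyl(dimethyl)silyl]oxy}-6α-nitrolabda-8,13Z-diene (trans-fused, H-5 α, CH3-10 β)
Conditions: 1,1'-(trans-cyclohexane-1,2-diyl)bis{3-[3,5-bis(trifluoromethyl)phenyl]thiourea} (20 mol%, enantiomer giving 23), 4 Å MS, toluene, −30 to 0 °C
Reagents that add atoms: none
Why: Proposed new method: the thiourea N–H bonds should bind the nitro oxygens and lower the LUMO of the (E)-nitroalkene, which then reacts with the electron-rich silyl dienol ether in a concerted but asynchronous [4+2] cycloaddition in which the C5–C10 bond is more advanced than the C6–C7 bond. The closest known reactions are the thermal intramolecular Diels–Alder reaction of (E)-1-nitrodeca-1,7,9-trienes to trans-decalins and the intermolecular nitroalkene Diels–Alder reaction under chiral hydrogen-bond-donor catalysis; their combination is untested. Ring B is the new cyclohexene made from the diene carbons C7–C10 and the dienophile carbons C5 and C6, and ring A closes in the same event because the C1–C4 chain links the diene terminus C10 to C5, a fused six-membered closure across the tether. The trans fusion at C5 and C10 follows from the transition state with the tether anti and the nitro group endo; suprafacial addition turns the E nitroalkene into the 6α-nitro group (trans to C4) and the E enol ether into the 7α-silyloxy group (cis to C1), and the C9=C10 geometry makes the C10 methyl β. The step needs endo/anti selectivity, which the nitro group and the chair-like four-atom tether with its gem-dimethyl group should supply, and facial selectivity, which rests on the chiral catalyst alone; closure through a nitronate oxygen must stay slower than carbon–carbon closure.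

Step 15
Reactants: 23 (5S,6R,7S,10S)-7α,15-bis{[tert-butyl(dimethyl)silyl]oxy}-6α-nitrolabda-8,13Z-diene
Product: 26 (5S,7S,10S)-7α,15-bis{[tert-butyl(dimethyl)silyl]oxy}labda-8,13Z-dien-6-one, via sodium nitronate 24 (not isolated), via imine 25 (not isolated)
Conditions: NaOMe, MeOH/THF, 0 °C; then aq. TiCl3, NH4OAc, rt
Reagents that add atoms: water, O
Why: Reductive Nef reaction: the sodium nitronate is reduced by trivalent titanium to the N–H imine, which is hydrolysed in the ammonium acetate buffer to the C6 ketone, and the near-neutral medium should spare both silyl ethers and the configurations at C5 and C7.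

Step 16
Reactants: 26 (5S,7S,10S)-7α,15-bis{[tert-butyl(dimethyl)silyl]oxy}labda-8,13Z-dien-6-one
Product: 27 (5S,6S,7S,10S)-7α,15-bis{[tert-butyl(dimethyl)silyl]oxy}labda-8,13Z-dien-6β-ol
Conditions: NaBH4, MeOH/THF, 0 °C
Reagents that add atoms: none
Why: Hydride reduction under steric approach control: the axial methyl groups on C4 and C10 shield the β face of the C6 carbonyl, so borohydride should attack from the α face and give the axial 6β-alcohol with the configuration required by the target.

Step 17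
Reactants: 27 (5S,6S,7S,10S)-7α,15-bis{[tert-butyl(dimethyl)silyl]oxy}labda-8,13Z-dien-6β-ol
Product: 28 (5S,6S,7S,10S)-7α,15-bis{[tert-butyl(dimethyl)silyl]oxy}labda-8,13Z-dien-6β-yl acetate
Conditions: Ac2O, DMAP, pyridine, 50 °C
Reagents that add atoms: acetic anhydride, CC(=O)OC(C)=O
Why: DMAP-catalysed acylation with acetic anhydride should esterify the hindered axial 6β-hydroxyl on warming, the two other oxygens being blocked as silyl ethers and the trans-diaxial arrangement of O6 and O7 preventing silyl migration.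

Step 18
Reactants: 28 (5S,6S,7S,10S)-7α,15-bis{[tert-butyl(dimethyl)silyl]oxy}labda-8,13Z-dien-6β-yl acetate
Product: 29 (5S,6S,7S,10S)-7α,15-dihydroxylabda-8,13Z-dien-6β-yl acetate (CNP0183298.2)
Conditions: HF·pyridine, pyridine/THF, 0 °C to rt
Reagents that add atoms: none
Why: Fluoride-induced desilylation with buffered HF·pyridine should remove both tert-butyldimethylsilyl groups while the acetate stays at O6, since neither hydrolysis nor acyl migration to the trans-diaxial O7 is expected under these mildly acidic conditions.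

Compound list
1 | (2Z)-3-methylpent-2-en-4-yn-1-ol | C#C/C(C)=C\CO | starting material
2 | tert-butyl(dimethyl){[(2Z)-3-methylpent-2-en-4-yn-1-yl]oxy}silane | C#C/C(C)=C\CO[Si](C)(C)C(C)(C)C | intermediate
3 | tert-butyl(dimethyl){[(2Z)-3-methylpenta-2,4-dien-1-yl]oxy}silane | C=C/C(C)=C\CO[Si](C)(C)C(C)(C)C | intermediate
4 | chlorobis(cyclopentadienyl)[(3Z)-5-{[tert-butyl(dimethyl)silyl]oxy}-3-methylpent-3-en-1-yl]zirconium | CC(C)(C)[Si](C)(C)OC/C=C(C)\CC[Zr](Cl)(C1C=CC=C1)C1C=CC=C1 | intermediate (not isolated)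
5 | tert-butyl{[(2Z)-5-iodo-3-methylpent-2-en-1-yl]oxy}dimethylsilane | CC(C)(C)[Si](C)(C)OC/C=C(C)\CCI | intermediate
6 | methyl acetoacetate (methyl 3-oxobutanoate) | CC(=O)CC(=O)OC | starting material
7 | methyl (5Z)-2-acetyl-7-{[tert-butyl(dimethyl)silyl]oxy}-5-methylhept-5-enoate (racemic) | COC(=O)C(CC/C(C)=C\CO[Si](C)(C)C(C)(C)C)C(C)=O | intermediate
8 | methyl (2E)-2-[(3Z)-5-{[tert-butyl(dimethyl)silyl]oxy}-3-methylpent-3-en-1-yl]-3-{[(4-methylphenyl)sulfonyl]oxy}but-2-enoate | COC(=O)/C(CC/C(C)=C\CO[Si](C)(C)C(C)(C)C)=C(\C)OS(=O)(=O)c1ccc(C)cc1 | intermediate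
9 | 2,2-dimethylpent-4-enal | C=CCC(C)(C)C=O | starting material
10 | 9-{[5-(9-borabicyclo[3.3.1]nonan-9-yl)-2,2-dimethylpentyl]oxy}-9-borabicyclo[3.3.1]nonane | CC(C)(COB1C2CCCC1CCC2)CCCB1C2CCCC1CCC2 | intermediate (not isolated)
11 | methyl (2E)-2-[(3Z)-5-{[tert-butyl(dimethyl)silyl]oxy}-3-methylpent-3-en-1-yl]-8-hydroxy-3,7,7-trimethyloct-2-enoate | COC(=O)/C(CC/C(C)=C\CO[Si](C)(C)C(C)(C)C)=C(\C)CCCC(C)(C)CO | intermediate
12 | (3E)-3-[(3Z)-5-{[tert-butyl(dimethyl)silyl]oxy}-3-methylpent-3-en-1-yl]-9-hydroxy-4,8,8-trimethyl-1-(trimethylsilyl)non-3-en-2-one | C[Si](C)(C)CC(=O)/C(CC/C(C)=C\CO[Si](C)(C)C(C)(C)C)=C(\C)CCCC(C)(C)CO | intermediate (not isolated)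
13 | (3E)-3-[(3Z)-5-{[tert-butyl(dimethyl)silyl]oxy}-3-methylpent-3-en-1-yl]-9-hydroxy-4,8,8-trimethylnon-3-en-2-one | CC(=O)/C(CC/C(C)=C\CO[Si](C)(C)C(C)(C)C)=C(\C)CCCC(C)(C)CO | intermediate
14 | (6E)-7-[(3Z)-5-{[tert-butyl(dimethyl)silyl]oxy}-3-methylpent-3-en-1-yl]-2,2,6,8-tetramethylnona-6,8-dien-1-ol | C=C(C)/C(CC/C(C)=C\CO[Si](C)(C)C(C)(C)C)=C(\C)CCCC(C)(C)CO | intermediate
15 | 9-{[(6E)-9-(9-borabicyclo[3.3.1]nonan-9-yl)-7-[(3Z)-5-{[tert-butyl(dimethyl)silyl]oxy}-3-methylpent-3-en-1-yl]-2,2,6,8-tetramethylnon-6-en-1-yl]oxy}-9-borabicyclo[3.3.1]nonane | CC(CB1C2CCCC1CCC2)/C(CC/C(C)=C\CO[Si](C)(C)C(C)(C)C)=C(\C)CCCC(C)(C)COB1C2CCCC1CCC2 | intermediate (not isolated)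
16 | (3E)-3-[(3Z)-5-{[tert-butyl(dimethyl)silyl]oxy}-3-methylpent-3-en-1-yl]-2,4,8,8-tetramethylnon-3-ene-1,9-diol (racemic) | OCC(C)/C(CC/C(C)=C\CO[Si](C)(C)C(C)(C)C)=C(\C)CCCC(C)(C)CO | intermediate
17 | (3E)-3-[(3Z)-5-{[tert-butyl(dimethyl)silyl]oxy}-3-methylpent-3-en-1-yl]-2,4,8,8-tetramethylnon-3-enedial (racemic) | O=CC(C)/C(CC/C(C)=C\CO[Si](C)(C)C(C)(C)C)=C(\C)CCCC(C)(C)C=O | intermediate
18 | (6E,8E)-9-{[tert-butyl(dimethyl)silyl]oxy}-7-[(3Z)-5-{[tert-butyl(dimethyl)silyl]oxy}-3-methylpent-3-en-1-yl]-2,2,6,8-tetramethylnona-6,8-dienal | O=CC(C)(C)CCC/C(C)=C(CC/C(C)=C\CO[Si](C)(C)C(C)(C)C)/C(C)=C/O[Si](C)(C)C(C)(C)C | intermediate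
19 | nitromethane | C[N+](=O)[O-] | starting material
20 | (7E,9E)-10-{[tert-butyl(dimethyl)silyl]oxy}-8-[(3Z)-5-{[tert-butyl(dimethyl)silyl]oxy}-3-methylpent-3-en-1-yl]-3,3,7,9-tetramethyl-1-nitrodeca-7,9-dien-2-ol (racemic) | [O-][N+](=O)CC(O)C(C)(C)CCC/C(C)=C(CC/C(C)=C\CO[Si](C)(C)C(C)(C)C)/C(C)=C/O[Si](C)(C)C(C)(C)C | intermediate
21 | methanesulfonate of 20, (7E,9E)-10-{[tert-butyl(dimethyl)silyl]oxy}-8-[(3Z)-5-{[tert-butyl(dimethyl)silyl]oxy}-3-methylpent-3-en-1-yl]-3,3,7,9-tetramethyl-1-nitrodeca-7,9-dien-2-yl methanesulfonate | [O-][N+](=O)CC(OS(C)(=O)=O)C(C)(C)CCC/C(C)=C(CC/C(C)=C\CO[Si](C)(C)C(C)(C)C)/C(C)=C/O[Si](C)(C)C(C)(C)C | intermediate (not isolated)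
22 | (1E,7E,9E)-10-{[tert-butyl(dimethyl)silyl]oxy}-8-[(3Z)-5-{[tert-butyl(dimethyl)silyl]oxy}-3-methylpent-3-en-1-yl]-3,3,7,9-tetramethyl-1-nitrodeca-1,7,9-triene | [O-][N+](=O)/C=C/C(C)(C)CCC/C(C)=C(CC/C(C)=C\CO[Si](C)(C)C(C)(C)C)/C(C)=C/O[Si](C)(C)C(C)(C)C | intermediate
23 | (5S,6R,7S,10S)-7α,15-bis{[tert-butyl(dimethyl)silyl]oxy}-6α-nitrolabda-8,13Z-diene | [O-][N+](=O)[C@H]1[C@@H](O[Si](C)(C)C(C)(C)C)C(C)=C(CC/C(C)=C\CO[Si](C)(C)C(C)(C)C)[C@@]2(C)CCCC(C)(C)[C@H]12 | intermediate
24 | sodium nitronate of 23 (sodium salt of the 6-aci-nitro form) | [Na+].[O-][N+]([O-])=C1[C@@H](O[Si](C)(C)C(C)(C)C)C(C)=C(CC/C(C)=C\CO[Si](C)(C)C(C)(C)C)[C@@]2(C)CCCC(C)(C)[C@H]12 | intermediate (not isolated)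
25 | (5S,7S,10S)-7α,15-bis{[tert-butyl(dimethyl)silyl]oxy}labda-8,13Z-dien-6-imine | N=C1[C@@H](O[Si](C)(C)C(C)(C)C)C(C)=C(CC/C(C)=C\CO[Si](C)(C)C(C)(C)C)[C@@]2(C)CCCC(C)(C)[C@H]12 | intermediate (not isolated)
26 | (5S,7S,10S)-7α,15-bis{[tert-butyl(dimethyl)silyl]oxy}labda-8,13Z-dien-6-one | O=C1[C@@H](O[Si](C)(C)C(C)(C)C)C(C)=C(CC/C(C)=C\CO[Si](C)(C)C(C)(C)C)[C@@]2(C)CCCC(C)(C)[C@H]12 | intermediate
27 | (5S,6S,7S,10S)-7α,15-bis{[tert-butyl(dimethyl)silyl]oxy}labda-8,13Z-dien-6β-ol | O[C@@H]1[C@@H](O[Si](C)(C)C(C)(C)C)C(C)=C(CC/C(C)=C\CO[Si](C)(C)C(C)(C)C)[C@@]2(C)CCCC(C)(C)[C@H]12 | intermediate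
28 | (5S,6S,7S,10S)-7α,15-bis{[tert-butyl(dimethyl)silyl]oxy}labda-8,13Z-dien-6β-yl acetate | CC(=O)O[C@@H]1[C@@H](O[Si](C)(C)C(C)(C)C)C(C)=C(CC/C(C)=C\CO[Si](C)(C)C(C)(C)C)[C@@]2(C)CCCC(C)(C)[C@H]12 | intermediate
29 | (5S,6S,7S,10S)-7α,15-dihydroxylabda-8,13Z-dien-6β-yl acetate (CNP0183298.2) | CC(=O)O[C@@H]1[C@@H](O)C(C)=C(CC/C(C)=C\CO)[C@@]2(C)CCCC(C)(C)[C@H]12 | target

Total step count: 18.
Longest linear sequence: 18 steps (1 to 29); building blocks 6, 9 and 19 enter without steps of their own.

Steps most likely to fail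

Step 14. The uncatalysed cycloaddition may run alongside the catalysed one, and the catalyst may discriminate poorly between the two faces of the nitroalkene, so that enantiomeric purity is lost. In addition, carbon–carbon bond formation at the crowded C10 terminus may be slow enough for silyl transfer or closure through nitronate oxygen to divert material. The fallback sets out from 22 and gives up catalyst control: heating 22 without catalyst in toluene at 80 °C, the established thermal mode for nitro-decatrienes, should give the racemic trans-fused adduct. That is 23 together with its mirror image, (5R,6S,7R,10R)-7β,15-bis{[tert-butyl(dimethyl)silyl]oxy}-6β-nitro-ent-labda-8,13Z-diene F1. The two are separated by preparative HPLC on a cellulose tris(3,5-dimethylphenylcarbamate) phase, and the route is rejoined at 23.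

Step 6. Oxidative addition at the crowded tetrasubstituted enol tosylate may be slow, so that hydrolysis of the tosylate by the aqueous base and protodeboronation of the alkylborane take over. The fallback sets out from 9 and replaces the boron/palladium coupling by an iron-catalysed Kumada-type coupling. Reduction of 9 (NaBH4, MeOH) gives 2,2-dimethylpent-4-en-1-ol F2. Peroxide-initiated anti-Markovnikov addition of HBr (HBr, dibenzoyl peroxide, pentane, 0 °C) gives 5-bromo-2,2-dimethylpentan-1-ol F3. Deprotonation with MeMgBr (1 equiv) and insertion of magnesium (Mg turnings, THF) gives the alkoxide Grignard reagent bromomagnesium 5-(bromomagnesio)-2,2-dimethylpentan-1-olate F4. Coupling of F4 with tosylate 8 (Fe(acac)3 5 mol%, THF/NMP, −20 °C) should proceed with retention of geometry, and aqueous work-up returns the route at 11.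

Step 15. The nitronate may expel the neighbouring silanolate (β-elimination towards a nitrodiene), or deprotonation at the hindered C6 may be too slow. The fallback sets out from 23 and avoids the nitronate. Reduction with SnCl2·2H2O, PhSH and Et3N in MeCN at rt should stop at the oxime, (5S,7S,10S)-7α,15-bis{[tert-butyl(dimethyl)silyl]oxy}labda-8,13Z-dien-6-one oxime F5. Deoximation of F5 with buffered aqueous TiCl3 (NH4OAc, THF/H2O, rt) then gives the ketone, and the route is rejoined at 26.

Further compounds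
F1 | step 14 | (5R,6S,7R,10R)-7β,15-bis{[tert-butyl(dimethyl)silyl]oxy}-6β-nitro-ent-labda-8,13Z-diene (enantiomer of 23) | [O-][N+](=O)[C@@H]1[C@H](O[Si](C)(C)C(C)(C)C)C(C)=C(CC/C(C)=C\CO[Si](C)(C)C(C)(C)C)[C@]2(C)CCCC(C)(C)[C@@H]12
F2 | step 6 | 2,2-dimethylpent-4-en-1-ol | C=CCC(C)(C)CO
F3 | step 6 | 5-bromo-2,2-dimethylpentan-1-ol | OCC(C)(C)CCCBr
F4 | step 6 | bromomagnesium 5-(bromomagnesio)-2,2-dimethylpentan-1-olate | Br[Mg]CCCC(C)(C)CO[Mg]Br
F5 | step 15 | (5S,7S,10S)-7α,15-bis{[tert-butyl(dimethyl)silyl]oxy}labda-8,13Z-dien-6-one oxime | ON=C1[C@@H](O[Si](C)(C)C(C)(C)C)C(C)=C(CC/C(C)=C\CO[Si](C)(C)C(C)(C)C)[C@@]2(C)CCCC(C)(C)[C@H]12
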